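# Proposed synthesis of CNP0173999.1 by a one-flask metallate shift / allylboration assembly

Numbering used throughout: the carbocycle runs from C1 (the ring carbon carrying CO2Me) through C2, C3, C4, C5 (butenolide α-carbon), C6 (β), C7 (γ, bearing the ring oxygen), C8, C9 (methyl), C10, C11, C12 (isopropyl) and C13 to C14 (carbinol).

## The problem

The target (35) is a 14-membered carbocycle bridged between C5 and C7 by a butenolide. The chain must therefore carry three trisubstituted alkenes (C1=C2 with the ester, C9=C10 with methyl, C11=C12 with isopropyl) before or while the large ring is closed. There are only two stereocentres, C7 (R) and C14 (S). They sit in a 1,8-relationship across the ring, so neither can direct the other and each needs its own source of chirality. Alkene geometry is as demanding as the stereocentres: C9=C10 and C11=C12 form a diene in which C10 is cis to C13, and at C1=C2 the ester is cis to C3, the less accessible isomer of a Baylis–Hillman-type hydroxy ester. Several groups are fragile: the γ-proton at C7 of the butenolide is acidic (base gives the 2-oxyfuran and erases the stereocentre), the C14 alcohol is allylic to an enoate, and the electron-rich diene does not tolerate strong protic acid. The butenolide and the free C14 hydroxyl therefore have to appear late and under near-neutral conditions. The opening feature is that the C14 carbinol is homoallylic to the C11=C12 alkene whose inner carbon C12 carries isopropyl. That is the product pattern of an aldehyde allylboration by an allylboronate substituted at its α-carbon (C11) and its 2-position (C12); the adjacent C1 enoate can be read as a former alkyne, which makes the aldehyde a small, reactive ynal.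

## Retrosynthesis

**Target 35 to macrolactone 34 (cut C5=C6).** Opening the butenolide alkene gives the 15-membered lactone 34 with a methylene on C5 and a vinyl group on C7. This cut is preferred to a cut of a ring C–C single bond (C3–C4 or C8–C9) because the ester tether makes the forward reaction a five-membered ring-closing metathesis and fixes the new alkene geometry. The forward step must engage a 1,1-disubstituted acrylate. No other olefin competes well: C9=C10 is E, so a six-membered closure onto C11 is impossible, and C1=C2 is trisubstituted and electron-poor.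

**34 to dihydroxy acid 32 (cut the acyl C–O bond to O–C7).** The lactone is opened to the seco acid 32. Acylation at the C7 hydroxyl closes a 15-membered ring, whereas the C14 hydroxyl could only give an eight-membered lactone containing the trans-disposed C1=C2 unit. C14 therefore needs no protection, which saves two steps against a protected variant. Acid 32 comes from diester 30 by unmasking the tert-butyl ester and the C7 silyl ether (through 31).

**30 to stannane 29 to propargylic alcohol 28 (cut C1–CO2Me, then return C1=C2 to an alkyne).** An aldol or Baylis–Hillman construction of the C1/C14 array would give the wrong enoate geometry or none at all. Hydroxyl-directed trans-hydrostannation followed by methoxycarbonylation places the ester cis to C3 by mechanism. The precursor 28 is acyclic and has lost the ester and one alkene. The forward steps must put tin on C1 and hydrogen on C2 from opposite faces while diene, acrylate and vinyl group look on.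

**28 to chloroboronate 15, Grignard reagent 17 and ynal 24 (cut C11–C12 and C13–C14).** This is the key disconnection. Cutting C13–C14 alone would need a separately made chiral allylboronate, and cutting C10–C11 (a diene cross-coupling) would leave C14 and the C11=C12 geometry as separate problems. The double cut divides the molecule into three pieces of five to eight carbons and lets one stereocentre on boron-bearing C11 set both the C11=C12 geometry and C14. The forward reaction must keep the C11 configuration of 15, migrate the alkenyl group with inversion (through 25 to 26), and transfer the allyl unit through C13 and not C9 (through 27).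

**15 to alkenylboronate 13 to iodide 10 to alkyne 8 (cut C10–C11, then C10–B and C9–CH3).** The chlorine-bearing C11 is a one-carbon insertion into the C10–B bond of 13 (via 14), and the C2-symmetric diol on boron selects the configuration. Boronate 13 comes from iodide 10 (via 11 and 12), and 10 from syn-carbometallation of alkyne 8 (via 9), which sets the 9E geometry. Each precursor is simpler by one carbon or one functional group.

**8 to enynol 7 to chlorohydrin 4 to (R)-epichlorohydrin 1 and ethynyltrimethylsilane 2.** C7 is taken from the chiral pool and not from a resolution. The epoxide carbon of 1 becomes C8, the chloromethyl carbon becomes C6 after a one-carbon ylide homologation (via 5 and 6), and the acetylide 3 supplies C9 and C10. No step touches the stereocentre.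

**24 to enyne ester 22 to phosphonate 21 to phosphonoacetate 18 and 4-bromobut-1-yne 19; 17 from bromide 16.** The C5 acrylate is made by alkylation of 18 (via enolate 20) and methylenation, and C14 is added last by formylation of the alkyne (via 23). The tert-butyl ester is chosen because it resists 1,2-addition and can later be cleaved without protic acid.

## Roads not taken

**Alternative 1: decarboxylative allylation with ring contraction.** The cut is C7–C8. The forward step would ionise the 16-membered allyl furan-2-yl carbonate A1 with zerovalent palladium (for example Pd2(dba)3 with a chiral ligand). After decarboxylation the furanolate would attack the allyl terminus C8 through C7 and give the silyl ether A2 of the target.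
- Merits: one catalytic step creates the C7–C8 bond, the C7 stereocentre and the butenolide, and needs no metathesis.
- Weak points: the allyl unit is the end of the C9–C12 diene, so ionisation gives a pentadienyl palladium species that can be attacked at C8, C10 or C12 and can lose the 9E geometry by η3–η1–η3 isomerisation. The furanolate is ambident (C5 against C7). The C7 configuration would rest on a ligand acting inside a macrocycle far from C14. A1 itself needs a macrocyclisation of its own.
- Comparison: the end game of this road is shorter than steps 14 to 16 of the chosen plan. The chosen plan sets against this a C7 centre bought from the chiral pool and a diene that never meets π-allyl chemistry.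

**Alternative 2: cyclopropenone–aldehyde (3+2) macroannulation.** The cuts are C6–C7 and the lactone C–O bond. A chiral phosphine would open the cyclopropenone of the acyclic aldehyde A3 to a ketene ylide whose C6 adds to the C7 aldehyde. The alkoxide then closes onto the ketene carbon to give A4, the triethylsilyl ether of the target.
- Merits: butenolide, C7 and the 14-membered ring arise together in a redox-neutral, catalytic step; on paper this is the most step-economic ring closure of all four plans.
- Weak points: the annulation is known between separate partners, not as a macrocyclisation, so oligomerisation competes. The C7 aldehyde of A3 is β,γ-unsaturated and sits next to the diene, so a nucleophilic, basic phosphine invites enolisation and conjugation. The phosphine can also add to the enoate. Facial control at C7 by a chiral phosphine in a ring closure of this size is untested, and the monosubstituted cyclopropenone must survive the fragment assembly.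
- Comparison: if it worked it would beat the chosen lactonisation/metathesis pair by two steps. The chosen plan accepts those steps in exchange for ring closures of established type and a pre-set C7.

**Alternative 3: ring-closing alkyne metathesis, then trans-hydrostannation.** The cut is C1≡C2. A molybdenum alkylidyne of the type (Ph3SiO)3Mo≡C(C6H4OMe-4) would close the methyl-capped diyne A5 to the cycloalkyne A6, which after desilylation would enter the same hydrostannation and methoxycarbonylation as steps 12 and 13.
- Merits: alkyne metathesis is dependable for 14-membered rings, raises no geometry question, tolerates butenolide and diene, and closes the ring far from both stereocentres. As a ring closure it is at least as secure as the macrolactonisation of 32, probably more so.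
- Weak points: the base-sensitive butenolide must be carried through more steps. A5 still needs its own solution for the C11=C12 geometry and for C14, most plausibly the same allylboration. The hydrostannation would then run on a strained macrocycle next to a butenolide.
- Comparison: the chosen plan sets against the better ring closure its convergence. Three fragments are joined, the diene geometry is fixed and C14 is set in one flask, and the tin and palladium chemistry is done on an acyclic substrate.

Key step: step 11

## Route

Remark on the chemistry: the sense of induction in step 6 (the (S,S)-diol giving the 11R chloride) is taken from the zinc-chelated transition-state model of the homologation; if it proves to be the reverse, the (R,R)-diol is used in step 5 and nothing else changes.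

Step 1
Reactants: 1 (R)-epichlorohydrin; 2 ethynyltrimethylsilane
Product: 4 (2R)-1-chloro-5-(trimethylsilyl)pent-4-yn-2-ol, via lithium (trimethylsilyl)acetylide 3 (not isolated)
Conditions: 2, n-BuLi, THF, −78 °C; BF3·OEt2; then 1, −78 °C; H2O
Reagents that add atoms: none
Why: Boron trifluoride-promoted SN2 opening of the epoxide at its unsubstituted carbon by the lithium acetylide, at a temperature where the chloride is not displaced; the carbinol carbon that becomes C7 is taken unchanged from the chiral pool.

Step 2
Reactants: 4 (2R)-1-chloro-5-(trimethylsilyl)pent-4-yn-2-ol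
Product: 7 (3R)-hex-1-en-5-yn-3-ol, via epoxide 5 (not isolated), via silylated enynol 6 (not isolated)
Conditions: Me3S+ I−, n-BuLi, THF, −10 °C → rt; then K2CO3, MeOH, rt
Reagents that add atoms: trimethylsulfonium iodide, C[S+](C)C.[I-]
Why: The sulfonium ylide closes the chlorohydrin to the epoxide, opens it at CH2, and the betaine loses dimethyl sulfide (one-carbon homologation of an epoxide to an allylic alcohol with a Corey–Chaykovsky reagent); the stereocentre is not involved and stays R. Basic methanolysis then removes the alkynylsilane.

Step 3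
Reactants: 7 (3R)-hex-1-en-5-yn-3-ol
Product: 8 (3R)-3-[(tert-butyldimethylsilyl)oxy]hex-1-en-5-yne
Conditions: TBSCl, imidazole, DMF, rt
Reagents that add atoms: tert-butyldimethylsilyl chloride, CC(C)(C)[Si](C)(C)Cl
Why: Standard silylation of a secondary alcohol; this silyl ether is chosen because it should survive Me3Al, t-BuLi and the acidic methanol of step 13 (where a triethylsilyl ether would be lost) and falls to fluoride in step 14.

Step 4
Reactants: 8 (3R)-3-[(tert-butyldimethylsilyl)oxy]hex-1-en-5-yne
Product: 10 (3R,5E)-3-[(tert-butyldimethylsilyl)oxy]-6-iodo-5-methylhexa-1,5-diene, via alkenylalane 9 (not isolated)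
Conditions: Me3Al, Cp2ZrCl2, CH2Cl2, 0 °C → rt; then I2, THF, −30 °C
Reagents that add atoms: trimethylaluminium, C[Al](C)C; iodine, II
Why: Negishi zirconium-catalysed carboalumination adds methyl and aluminium syn across the alkyne, methyl to the internal carbon C9 and aluminium to C10; iodinolysis with retention gives the E iodide. The monosubstituted alkene is not carbometallated under these conditions.

Step 5
Reactants: 10 (3R,5E)-3-[(tert-butyldimethylsilyl)oxy]-6-iodo-5-methylhexa-1,5-diene
Product: 13 (4S,5S)-2-[(1E,4R)-4-[(tert-butyldimethylsilyl)oxy]-2-methylhexa-1,5-dien-1-yl]-4,5-dicyclohexyl-1,3,2-dioxaborolane, via alkenyllithium 11 (not isolated), via alkenylboronic acid 12 (not isolated)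
Conditions: t-BuLi, Et2O, −78 °C; B(OiPr)3, −78 °C → rt; aq. NH4Cl; then (1S,2S)-1,2-dicyclohexylethane-1,2-diol, MgSO4, Et2O, rt
Reagents that add atoms: triisopropyl borate, CC(C)OB(OC(C)C)OC(C)C; (1S,2S)-1,2-dicyclohexylethane-1,2-diol, O[C@@H](C1CCCCC1)[C@H](C1CCCCC1)O
Why: Iodine–lithium exchange with retention of alkene geometry, borylation, and esterification of the crude boronic acid with the C2-symmetric diol that controls step 6.

Step 6
Reactants: 13 (4S,5S)-2-[(1E,4R)-4-[(tert-butyldimethylsilyl)oxy]-2-methylhexa-1,5-dien-1-yl]-4,5-dicyclohexyl-1,3,2-dioxaborolane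
Product: 15 (4S,5S)-2-[(1R,2E,5R)-5-[(tert-butyldimethylsilyl)oxy]-1-chloro-3-methylhepta-2,6-dien-1-yl]-4,5-dicyclohexyl-1,3,2-dioxaborolane, via lithium ate complex 14 (not isolated)
Conditions: CH2Cl2, n-BuLi, THF, −100 °C; 13; ZnCl2, −100 → 0 °C; salts removed with pentane, used at once
Reagents that add atoms: dichloromethane, ClCCl
Why: Matteson homologation: dichloromethyllithium adds to boron, and in the zinc chloride-chelated ate complex the alkenyl group migrates to carbon with loss of one of the two diastereotopic chlorides; the (S,S)-diol decides which chloride leaves and sets C11 as R. Zinc chloride also binds the released chloride and so limits epimerisation by chloride exchange; the allylic chloride is neither chromatographed nor stored.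

Step 7
Reactants: 16 2-bromo-3-methylbut-1-ene
Product: 17 (3-methylbut-1-en-2-yl)magnesium bromide
Conditions: Mg, 1,2-dibromoethane (cat.), THF, rt → 45 °C; titrated
Reagents that add atoms: magnesium, [Mg]
Why: Insertion of magnesium into the alkenyl C–Br bond (Grignard formation); titration allows exactly one equivalent to be used in step 11.

Step 8
Reactants: 18 tert-butyl 2-(diethoxyphosphoryl)acetate; 19 4-bromobut-1-yne
Product: 21 tert-butyl 2-(diethoxyphosphoryl)hex-5-ynoate (racemic), via sodium enolate 20 (not isolated)
Conditions: NaH, DMF, 0 °C; then 19, rt → 50 °C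
Reagents that add atoms: none
Why: SN2 alkylation of the stabilised phosphonoacetate anion by the primary homopropargylic bromide; the soft, weakly basic anion limits elimination to the enyne and leaves the alkyne C–H alone.

Step 9
Reactants: 21 tert-butyl 2-(diethoxyphosphoryl)hex-5-ynoate
Product: 22 tert-butyl 2-methylidenehex-5-ynoate
Conditions: aq. HCHO, K2CO3, THF/H2O, rt
Reagents that add atoms: formaldehyde, C=O
Why: Horner–Wadsworth–Emmons methylenation with aqueous formaldehyde under carbonate conditions gives the 2-substituted acrylate and removes the stereocentre of 21.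

Step 10
Reactants: 22 tert-butyl 2-methylidenehex-5-ynoate
Product: 24 tert-butyl 2-methylidene-7-oxohept-5-ynoate, via lithium acetylide 23 (not isolated)
Conditions: LiN(SiMe3)2, THF, −78 °C; DMF, −78 → 0 °C; poured into cold aq. KH2PO4
Reagents that add atoms: N,N-dimethylformamide, CN(C)C=O
Why: Deprotonation of the alkyne C–H by a hindered amide that is a poor Michael donor, then formylation of the acetylide with DMF; the tert-butyl ester blocks 1,2-addition. The inverse buffered quench keeps liberated dimethylamine from adding to the ynal.

Step 11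
Reactants: 15 (4S,5S)-2-[(1R,2E,5R)-5-[(tert-butyldimethylsilyl)oxy]-1-chloro-3-methylhepta-2,6-dien-1-yl]-4,5-dicyclohexyl-1,3,2-dioxaborolane; 17 (3-methylbut-1-en-2-yl)magnesium bromide; 24 tert-butyl 2-methylidene-7-oxohept-5-ynoate
Product: 28 tert-butyl (7S,9E,11E,14R)-14-[(tert-butyldimethylsilyl)oxy]-7-hydroxy-12-methyl-2-methylidene-9-(propan-2-yl)hexadeca-9,11,15-trien-5-ynoate, via magnesium ate complex 25 (not isolated), via bis-allylic boronate 26 (not isolated), via borate ester 27 (not isolated)
Conditions: 17 (1.0 equiv), THF, −78 → 0 °C; then 24, −78 → −20 °C; pH 7 buffer, rt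
Reagents that add atoms: none
Why: The Grignard reagent 17 adds to boron of 15 at −78 °C to give the tetracoordinate complex 25, and on warming the 3-methylbut-1-en-2-yl group shifts from boron to C11 antiperiplanar to the departing chloride (1,2-metallate rearrangement, the Matteson substitution of an α-chloro boronic ester), so the C11–C12 bond forms with inversion and 26 is 11S. Boronate 26 is an α-substituted, 2-substituted allylboronic ester and adds to the ynal 24 through a closed six-membered chair (allylboration of Zimmerman–Traxler type), forming the C13–C14 bond; no ring is closed in either event. The new stereocentre C14 is controlled by C11: the alkynyl group of 24 lies equatorial, and the isopropyl group on C12 forces the dienyl substituent on C11 into the axial position to avoid developing allylic 1,2-strain, which relays 11S to 14S and places C10 cis to C13 in the new C11=C12 alkene. Site selectivity between the two allyl arms of 26 is required and is secured by substitution, since transfer through the unsubstituted C13 terminus is much faster than through the fully substituted C9 terminus, which would create a quaternary carbon. The aldehyde is preferred over the acrylate of 24 because only a carbonyl oxygen can bind boron in the cyclic transition state, and the single equivalent of 17 is consumed at boron before 24 is added. The closest precedents are the Grignard substitution of α-chloro allylboronic esters and the chirality-transferring allylboration of aldehydes by α-substituted allylboronic esters; here they are run in one flask. The (S,S)-diol is a spectator in the second event and is released when the borate ester 27 is hydrolysed.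

Step 12
Reactants: 28 tert-butyl (7S,9E,11E,14R)-14-[(tert-butyldimethylsilyl)oxy]-7-hydroxy-12-methyl-2-methylidene-9-(propan-2-yl)hexadeca-9,11,15-trien-5-ynoate
Product: 29 tert-butyl (5Z,7S,9E,11E,14R)-14-[(tert-butyldimethylsilyl)oxy]-7-hydroxy-12-methyl-2-methylidene-9-(propan-2-yl)-6-(tributylstannyl)hexadeca-5,9,11,15-tetraenoate
Conditions: Bu3SnH, [Cp*RuCl]4 (cat.), CH2Cl2, rt
Reagents that add atoms: tributyltin hydride, CCCC[SnH](CCCC)CCCC
Why: Ruthenium-catalysed trans-hydrostannation steered by the free propargylic hydroxyl, which hydrogen-bonds to the chloride ligand: tin goes to the proximal carbon C1 and hydrogen to C2 from the opposite face, so C3 ends cis to tin. The diene is substituted at both termini and cannot reach the s-cis form needed to bind the catalyst in η4 fashion.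

Step 13
Reactants: 29 tert-butyl (5Z,7S,9E,11E,14R)-14-[(tert-butyldimethylsilyl)oxy]-7-hydroxy-12-methyl-2-methylidene-9-(propan-2-yl)-6-(tributylstannyl)hexadeca-5,9,11,15-tetraenoate
Product: 30 tert-butyl (5Z,7S,9E,11E,14R)-14-[(tert-butyldimethylsilyl)oxy]-7-hydroxy-6-(methoxycarbonyl)-12-methyl-2-methylidene-9-(propan-2-yl)hexadeca-5,9,11,15-tetraenoate
Conditions: Pd(OAc)2 (cat.), Ph3As, 1,4-benzoquinone, CF3CO2H, CO (1 atm), MeOH, rt
Reagents that add atoms: carbon monoxide, [C-]#[O+]; methanol, CO
Why: Hydroxyl-assisted oxidative methoxycarbonylation of the alkenylstannane: tin-to-palladium exchange, CO insertion and methanolysis proceed with retention at C1, and benzoquinone reoxidises palladium. The ester thus ends cis to C3 as in the target.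

Step 14
Reactants: 30 tert-butyl (5Z,7S,9E,11E,14R)-14-[(tert-butyldimethylsilyl)oxy]-7-hydroxy-6-(methoxycarbonyl)-12-methyl-2-methylidene-9-(propan-2-yl)hexadeca-5,9,11,15-tetraenoate
Product: 32 (5Z,7S,9E,11E,14R)-7,14-dihydroxy-6-(methoxycarbonyl)-12-methyl-2-methylidene-9-(propan-2-yl)hexadeca-5,9,11,15-tetraenoic acid, via persilylated ester 31 (not isolated)
Conditions: TMSOTf, 2,6-lutidine, CH2Cl2, 0 °C; then HF·pyridine, pyridine, THF, 0 °C → rt
Reagents that add atoms: none
Why: Silyl triflate-mediated cleavage of the tert-butyl ester under buffered aprotic conditions that spare the diene (the C14 hydroxyl is silylated in passing), then fluoride removal of all three silyl groups; the methyl ester is untouched.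

Step 15
Reactants: 32 (5Z,7S,9E,11E,14R)-7,14-dihydroxy-6-(methoxycarbonyl)-12-methyl-2-methylidene-9-(propan-2-yl)hexadeca-5,9,11,15-tetraenoic acid
Product: 34 methyl (6Z,8S,10E,12E,15R)-15-ethenyl-8-hydroxy-13-methyl-3-methylidene-2-oxo-10-(propan-2-yl)-1-oxacyclopentadeca-6,10,12-triene-7-carboxylate, via mixed anhydride 33 (not isolated)
Conditions: 2,4,6-Cl3C6H2COCl, Et3N, THF, rt; then slow addition to DMAP, toluene, 60 °C, high dilution
Reagents that add atoms: none
Why: Yamaguchi macrolactonisation: the mixed anhydride acylates the C7 hydroxyl to close the 15-membered ring, with retention at C7 because the alcohol is the nucleophile. The C14 hydroxyl could only form an eight-membered lactone containing the trans-disposed C1=C2 unit and is left free.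

Step 16
Reactants: 34 methyl (6Z,8S,10E,12E,15R)-15-ethenyl-8-hydroxy-13-methyl-3-methylidene-2-oxo-10-(propan-2-yl)-1-oxacyclopentadeca-6,10,12-triene-7-carboxylate
Product: 35 methyl (4Z,6S,8E,10E,13R)-6-hydroxy-11-methyl-15-oxo-8-(propan-2-yl)-14-oxabicyclo[11.2.1]hexadeca-1(16),4,8,10-tetraene-5-carboxylate (the target)
Conditions: second-generation Grubbs catalyst (H2IMes)(PCy3)Cl2Ru=CHPh, toluene, 80 °C, dilute, argon sweep
Reagents that add atoms: none
Why: Ring-closing metathesis: the ruthenium alkylidene forms at the C6 vinyl group and closes onto the acrylate methylene of C5, releasing ethene; the five-membered ring fixes the geometry of the new trisubstituted alkene and converts the 15-membered lactone into the 14-membered carbocycle. The E geometry of C9=C10 rules out a six-membered closure onto C11, and no base is present that could epimerise C7.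

## Compound list

1 | (R)-epichlorohydrin, (2R)-2-(chloromethyl)oxirane | ClC[C@H]1CO1 | starting material
2 | ethynyltrimethylsilane | C#C[Si](C)(C)C | starting material
3 | lithium (trimethylsilyl)acetylide | [Li]C#C[Si](C)(C)C | intermediate
4 | (2R)-1-chloro-5-(trimethylsilyl)pent-4-yn-2-ol | ClC[C@H](O)CC#C[Si](C)(C)C | intermediate
5 | (2R)-2-[3-(trimethylsilyl)prop-2-yn-1-yl]oxirane | C1[C@@H](CC#C[Si](C)(C)C)O1 | intermediate
6 | (3R)-6-(trimethylsilyl)hex-1-en-5-yn-3-ol | C=C[C@H](O)CC#C[Si](C)(C)C | intermediate
7 | (3R)-hex-1-en-5-yn-3-ol | C=C[C@H](O)CC#C | intermediate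
8 | (3R)-3-[(tert-butyldimethylsilyl)oxy]hex-1-en-5-yne | C=C[C@H](O[Si](C)(C)C(C)(C)C)CC#C | intermediate
9 | [(1E,4R)-4-[(tert-butyldimethylsilyl)oxy]-2-methylhexa-1,5-dien-1-yl]dimethylalane | C=C[C@H](O[Si](C)(C)C(C)(C)C)C/C(C)=C/[Al](C)C | intermediate
10 | (3R,5E)-3-[(tert-butyldimethylsilyl)oxy]-6-iodo-5-methylhexa-1,5-diene | C=C[C@H](O[Si](C)(C)C(C)(C)C)C/C(C)=C/I | intermediate
11 | [(1E,4R)-4-[(tert-butyldimethylsilyl)oxy]-2-methylhexa-1,5-dien-1-yl]lithium | C=C[C@H](O[Si](C)(C)C(C)(C)C)C/C(C)=C/[Li] | intermediate
12 | [(1E,4R)-4-[(tert-butyldimethylsilyl)oxy]-2-methylhexa-1,5-dien-1-yl]boronic acid | C=C[C@H](O[Si](C)(C)C(C)(C)C)C/C(C)=C/B(O)O | intermediate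
13 | (4S,5S)-2-[(1E,4R)-4-[(tert-butyldimethylsilyl)oxy]-2-methylhexa-1,5-dien-1-yl]-4,5-dicyclohexyl-1,3,2-dioxaborolane | C=C[C@H](O[Si](C)(C)C(C)(C)C)C/C(C)=C/B1O[C@@H](C2CCCCC2)[C@H](C2CCCCC2)O1 | intermediate
14 | lithium (dichloromethyl)borate of 13 (ate complex) | C=C[C@H](O[Si](C)(C)C(C)(C)C)C/C(C)=C/[B-]1(C(Cl)Cl)O[C@@H](C2CCCCC2)[C@H](C2CCCCC2)O1.[Li+] | intermediate
15 | (4S,5S)-2-[(1R,2E,5R)-5-[(tert-butyldimethylsilyl)oxy]-1-chloro-3-methylhepta-2,6-dien-1-yl]-4,5-dicyclohexyl-1,3,2-dioxaborolane | C=C[C@H](O[Si](C)(C)C(C)(C)C)C/C(C)=C/[C@H](Cl)B1O[C@@H](C2CCCCC2)[C@H](C2CCCCC2)O1 | intermediate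
16 | 2-bromo-3-methylbut-1-ene | CC(C)C(Br)=C | starting material
17 | (3-methylbut-1-en-2-yl)magnesium bromide | CC(C)C(=C)[Mg]Br | intermediate
18 | tert-butyl 2-(diethoxyphosphoryl)acetate | CCOP(=O)(OCC)CC(=O)OC(C)(C)C | starting material
19 | 4-bromobut-1-yne | BrCCC#C | starting material
20 | sodium enolate of 18 | CCOP(=O)(OCC)[CH-]C(=O)OC(C)(C)C.[Na+] | intermediate
21 | tert-butyl 2-(diethoxyphosphoryl)hex-5-ynoate (racemic) | CCOP(=O)(OCC)C(CCC#C)C(=O)OC(C)(C)C | intermediate
22 | tert-butyl 2-methylidenehex-5-ynoate | C=C(CCC#C)C(=O)OC(C)(C)C | intermediate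
23 | lithium acetylide of 22 | [Li]C#CCCC(=C)C(=O)OC(C)(C)C | intermediate
24 | tert-butyl 2-methylidene-7-oxohept-5-ynoate | O=CC#CCCC(=C)C(=O)OC(C)(C)C | intermediate
25 | bromomagnesium alkenyl(α-chloroallyl)borate (ate complex of 15 and 17) | C=C[C@H](O[Si](C)(C)C(C)(C)C)C/C(C)=C/[C@H](Cl)[B-]1(C(=C)C(C)C)O[C@@H](C2CCCCC2)[C@H](C2CCCCC2)O1.[Mg+]Br | intermediate
26 | (4S,5S)-2-[(3S,4E,7R)-7-[(tert-butyldimethylsilyl)oxy]-5-methyl-2-(propan-2-yl)nona-1,4,8-trien-3-yl]-4,5-dicyclohexyl-1,3,2-dioxaborolane | C=C[C@H](O[Si](C)(C)C(C)(C)C)C/C(C)=C/[C@@H](C(=C)C(C)C)B1O[C@@H](C2CCCCC2)[C@H](C2CCCCC2)O1 | intermediate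
27 | borate ester of 28 with the (S,S)-diol (2-alkoxy-4,5-dicyclohexyl-1,3,2-dioxaborolane) | C=C[C@H](O[Si](C)(C)C(C)(C)C)C/C(C)=C/C=C(/C(C)C)C[C@H](OB1O[C@@H](C2CCCCC2)[C@H](C2CCCCC2)O1)C#CCCC(=C)C(=O)OC(C)(C)C | intermediate
28 | tert-butyl (7S,9E,11E,14R)-14-[(tert-butyldimethylsilyl)oxy]-7-hydroxy-12-methyl-2-methylidene-9-(propan-2-yl)hexadeca-9,11,15-trien-5-ynoate | C=C[C@H](O[Si](C)(C)C(C)(C)C)C/C(C)=C/C=C(/C(C)C)C[C@H](O)C#CCCC(=C)C(=O)OC(C)(C)C | intermediate
29 | tert-butyl (5Z,7S,9E,11E,14R)-14-[(tert-butyldimethylsilyl)oxy]-7-hydroxy-12-methyl-2-methylidene-9-(propan-2-yl)-6-(tributylstannyl)hexadeca-5,9,11,15-tetraenoate | C=C[C@H](O[Si](C)(C)C(C)(C)C)C/C(C)=C/C=C(/C(C)C)C[C@H](O)/C(=C/CCC(=C)C(=O)OC(C)(C)C)[Sn](CCCC)(CCCC)CCCC | intermediate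
30 | tert-butyl (5Z,7S,9E,11E,14R)-14-[(tert-butyldimethylsilyl)oxy]-7-hydroxy-6-(methoxycarbonyl)-12-methyl-2-methylidene-9-(propan-2-yl)hexadeca-5,9,11,15-tetraenoate | C=C[C@H](O[Si](C)(C)C(C)(C)C)C/C(C)=C/C=C(/C(C)C)C[C@H](O)/C(=C/CCC(=C)C(=O)OC(C)(C)C)C(=O)OC | intermediate
31 | trimethylsilyl (5Z,7S,9E,11E,14R)-14-[(tert-butyldimethylsilyl)oxy]-6-(methoxycarbonyl)-12-methyl-2-methylidene-9-(propan-2-yl)-7-[(trimethylsilyl)oxy]hexadeca-5,9,11,15-tetraenoate | C=C[C@H](O[Si](C)(C)C(C)(C)C)C/C(C)=C/C=C(/C(C)C)C[C@H](O[Si](C)(C)C)/C(=C/CCC(=C)C(=O)O[Si](C)(C)C)C(=O)OC | intermediate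
32 | (5Z,7S,9E,11E,14R)-7,14-dihydroxy-6-(methoxycarbonyl)-12-methyl-2-methylidene-9-(propan-2-yl)hexadeca-5,9,11,15-tetraenoic acid | C=C[C@H](O)C/C(C)=C/C=C(/C(C)C)C[C@H](O)/C(=C/CCC(=C)C(=O)O)C(=O)OC | intermediate
33 | mixed anhydride of 32 with 2,4,6-trichlorobenzoic acid | C=C[C@H](O)C/C(C)=C/C=C(/C(C)C)C[C@H](O)/C(=C/CCC(=C)C(=O)OC(=O)c1c(Cl)cc(Cl)cc1Cl)C(=O)OC | intermediate
34 | methyl (6Z,8S,10E,12E,15R)-15-ethenyl-8-hydroxy-13-methyl-3-methylidene-2-oxo-10-(propan-2-yl)-1-oxacyclopentadeca-6,10,12-triene-7-carboxylate | C=C[C@H]1C/C(C)=C/C=C(/C(C)C)C[C@H](O)/C(=C/CCC(=C)C(=O)O1)C(=O)OC | intermediate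
35 | methyl (4Z,6S,8E,10E,13R)-6-hydroxy-11-methyl-15-oxo-8-(propan-2-yl)-14-oxabicyclo[11.2.1]hexadeca-1(16),4,8,10-tetraene-5-carboxylate | COC(=O)/C1=C\CCC2=C[C@@H](C/C(C)=C/C=C(/C(C)C)C[C@@H]1O)OC2=O | target

## Step count and least certain steps

Total step count: 16 steps. Longest linear sequence: 12 steps (steps 1 to 6 and 11 to 16, from 1).

**Step 11 (key step).** The most likely failure is partial loss of the C11 configuration before the allyl transfer. This can happen by chloride exchange or ionisation in 15, or by a 1,3-boron shift in 26, and it would show up as erosion of the configuration at C14. A smaller share of allyl transfer through C9 is the second concern. Fallback: the step is then asked only for connectivity and alkene geometry, since both C11 epimers pass through the axial transition state and give the same C11=C12 geometry, and C14 is reset by reagent control. The fallback sets out from 28 as obtained. Oxidation with MnO2 in CH2Cl2 gives the ynone tert-butyl (9E,11E,14R)-14-[(tert-butyldimethylsilyl)oxy]-12-methyl-2-methylidene-7-oxo-9-(propan-2-yl)hexadeca-9,11,15-trien-5-ynoate F1. Noyori transfer hydrogenation of F1 with RuCl(p-cymene)[(S,S)-TsDPEN] in iPrOH, the ligand enantiomer that gives S carbinols from simple alkynyl ketones, returns to the route at 28.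

**Step 6.** The chloride of 15 is a prenyl-type allylic chloride. Ionisation or chloride exchange during the zinc chloride-assisted rearrangement or on handling can epimerise C11 or move the chlorine to C9. Fallback: the roles of the two alkenyl groups are exchanged so that the chlorine sits on an allyl unit with an unsubstituted terminus, which ionises far less readily. The fallback sets out from 17 and from alkenyllithium 11 (made from 10 as in step 5).
- Borylation of 17 with B(OMe)3 and esterification with (1R,2R)-1,2-dicyclohexylethane-1,2-diol gives (4R,5R)-4,5-dicyclohexyl-2-(3-methylbut-1-en-2-yl)-1,3,2-dioxaborolane F2.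
- Homologation with LiCHCl2/ZnCl2 gives (4R,5R)-2-[(1S)-1-chloro-3-methyl-2-methylidenebutyl]-4,5-dicyclohexyl-1,3,2-dioxaborolane F3.
- Addition of 11 at −78 °C and warming displaces chloride with inversion and gives (4R,5R)-2-[(3S,4E,7R)-7-[(tert-butyldimethylsilyl)oxy]-5-methyl-2-(propan-2-yl)nona-1,4,8-trien-3-yl]-4,5-dicyclohexyl-1,3,2-dioxaborolane F4. This has the same 11S configuration as 26, which is why the enantiomeric diol is needed.
- Addition of 24 gives the borate ester of 28 with the (R,R)-diol F5, and hydrolysis returns to the route at 28.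

The price is that the bond made by migration is then C10–C11 and not C11–C12; the allylboration is unchanged.

**Step 10.** The acrylate of 22 may be attacked by the amide base or by the acetylide 23 (conjugate addition, oligomerisation) before formylation is complete. Fallback: C14 is introduced before the acrylate exists and at the alcohol oxidation level. The fallback sets out from 21. Double deprotonation with LiN(iPr)2 (2.1 equiv, THF, −78 °C) and treatment with paraformaldehyde hydroxymethylates the acetylide and methylenates the phosphonate carbanion in the same flask, giving tert-butyl 7-hydroxy-2-methylidenehept-5-ynoate F6. Oxidation of F6 with MnO2 in CH2Cl2 returns to the route at 24.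

**Step 13.** Protodestannation of 29 in the acidic methanol can outrun the tin-to-palladium exchange and give the C1–H alkene. Fallback: a two-stage carbonylation without acid. The fallback sets out from 29. Iododestannylation with I2 in CH2Cl2 at 0 °C (retention) gives tert-butyl (5Z,7S,9E,11E,14R)-14-[(tert-butyldimethylsilyl)oxy]-7-hydroxy-6-iodo-12-methyl-2-methylidene-9-(propan-2-yl)hexadeca-5,9,11,15-tetraenoate F7. Carbonylation of F7 with PdCl2(PPh3)2, CO, Et3N and MeOH at 50 °C returns to the route at 30.

**Step 15.** Intermolecular esterification through either hydroxyl (oligomers), or acyl transfer to the unprotected C14 hydroxyl, may compete with closure of the 15-membered ring. Fallback: C14 is carried as a triisopropylsilyl ether through both ring closures. The fallback sets out from 30.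
- TIPSOTf and then TMSOTf with 2,6-lutidine, followed by aqueous work-up, give (5Z,7S,9E,11E,14R)-14-[(tert-butyldimethylsilyl)oxy]-6-(methoxycarbonyl)-12-methyl-2-methylidene-9-(propan-2-yl)-7-[(triisopropylsilyl)oxy]hexadeca-5,9,11,15-tetraenoic acid F8.
- Camphorsulfonic acid in MeOH at 0 °C removes the less hindered tert-butyldimethylsilyl ether and gives the C7 alcohol (5Z,7S,9E,11E,14R)-14-hydroxy-6-(methoxycarbonyl)-12-methyl-2-methylidene-9-(propan-2-yl)-7-[(triisopropylsilyl)oxy]hexadeca-5,9,11,15-tetraenoic acid F9.
- Lactonisation as in step 15 gives the macrolactone methyl (6Z,8S,10E,12E,15R)-15-ethenyl-13-methyl-3-methylidene-2-oxo-10-(propan-2-yl)-8-[(triisopropylsilyl)oxy]-1-oxacyclopentadeca-6,10,12-triene-7-carboxylate F10.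
- Metathesis as in step 16 gives the C14 triisopropylsilyl ether of the target F11.
- HF·pyridine in THF returns to the route at 35.

## Further compounds

F1 | step 11 | tert-butyl (9E,11E,14R)-14-[(tert-butyldimethylsilyl)oxy]-12-methyl-2-methylidene-7-oxo-9-(propan-2-yl)hexadeca-9,11,15-trien-5-ynoate | C=C[C@H](O[Si](C)(C)C(C)(C)C)C/C(C)=C/C=C(/C(C)C)CC(=O)C#CCCC(=C)C(=O)OC(C)(C)C
F2 | step 6 | (4R,5R)-4,5-dicyclohexyl-2-(3-methylbut-1-en-2-yl)-1,3,2-dioxaborolane | CC(C)C(=C)B1O[C@H](C2CCCCC2)[C@@H](C2CCCCC2)O1
F3 | step 6 | (4R,5R)-2-[(1S)-1-chloro-3-methyl-2-methylidenebutyl]-4,5-dicyclohexyl-1,3,2-dioxaborolane | CC(C)C(=C)[C@@H](Cl)B1O[C@H](C2CCCCC2)[C@@H](C2CCCCC2)O1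
F4 | step 6 | (4R,5R)-2-[(3S,4E,7R)-7-[(tert-butyldimethylsilyl)oxy]-5-methyl-2-(propan-2-yl)nona-1,4,8-trien-3-yl]-4,5-dicyclohexyl-1,3,2-dioxaborolane | C=C[C@H](O[Si](C)(C)C(C)(C)C)C/C(C)=C/[C@@H](C(=C)C(C)C)B1O[C@H](C2CCCCC2)[C@@H](C2CCCCC2)O1
F5 | step 6 | borate ester of 28 with the (R,R)-diol | C=C[C@H](O[Si](C)(C)C(C)(C)C)C/C(C)=C/C=C(/C(C)C)C[C@H](OB1O[C@H](C2CCCCC2)[C@@H](C2CCCCC2)O1)C#CCCC(=C)C(=O)OC(C)(C)C
F6 | step 10 | tert-butyl 7-hydroxy-2-methylidenehept-5-ynoate | OCC#CCCC(=C)C(=O)OC(C)(C)C
F7 | step 13 | tert-butyl (5Z,7S,9E,11E,14R)-14-[(tert-butyldimethylsilyl)oxy]-7-hydroxy-6-iodo-12-methyl-2-methylidene-9-(propan-2-yl)hexadeca-5,9,11,15-tetraenoate | C=C[C@H](O[Si](C)(C)C(C)(C)C)C/C(C)=C/C=C(/C(C)C)C[C@H](O)/C(I)=C/CCC(=C)C(=O)OC(C)(C)C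
F8 | step 15 | (5Z,7S,9E,11E,14R)-14-[(tert-butyldimethylsilyl)oxy]-6-(methoxycarbonyl)-12-methyl-2-methylidene-9-(propan-2-yl)-7-[(triisopropylsilyl)oxy]hexadeca-5,9,11,15-tetraenoic acid | C=C[C@H](O[Si](C)(C)C(C)(C)C)C/C(C)=C/C=C(/C(C)C)C[C@H](O[Si](C(C)C)(C(C)C)C(C)C)/C(=C/CCC(=C)C(=O)O)C(=O)OC
F9 | step 15 | (5Z,7S,9E,11E,14R)-14-hydroxy-6-(methoxycarbonyl)-12-methyl-2-methylidene-9-(propan-2-yl)-7-[(triisopropylsilyl)oxy]hexadeca-5,9,11,15-tetraenoic acid | C=C[C@H](O)C/C(C)=C/C=C(/C(C)C)C[C@H](O[Si](C(C)C)(C(C)C)C(C)C)/C(=C/CCC(=C)C(=O)O)C(=O)OC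
F10 | step 15 | methyl (6Z,8S,10E,12E,15R)-15-ethenyl-13-methyl-3-methylidene-2-oxo-10-(propan-2-yl)-8-[(triisopropylsilyl)oxy]-1-oxacyclopentadeca-6,10,12-triene-7-carboxylate | C=C[C@H]1C/C(C)=C/C=C(/C(C)C)C[C@H](O[Si](C(C)C)(C(C)C)C(C)C)/C(=C/CCC(=C)C(=O)O1)C(=O)OC
F11 | step 15 | C14 triisopropylsilyl ether of the target | COC(=O)/C1=C\CCC2=C[C@@H](C/C(C)=C/C=C(/C(C)C)C[C@@H]1O[Si](C(C)C)(C(C)C)C(C)C)OC2=O
A1 | alternative 1 | 16-membered allyl furan-2-yl carbonate, C14 tert-butyldimethylsilyl ether | COC(=O)/C1=C\CCc2ccoc2OC(=O)OC/C(C)=C/C=C(/C(C)C)C[C@@H]1O[Si](C)(C)C(C)(C)C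
A2 | alternative 1 | C14 tert-butyldimethylsilyl ether of the target | COC(=O)/C1=C\CCC2=C[C@@H](C/C(C)=C/C=C(/C(C)C)C[C@@H]1O[Si](C)(C)C(C)(C)C)OC2=O
A3 | alternative 2 | acyclic C7 aldehyde with a C5-substituted cyclopropenone, C14 triethylsilyl ether | O=CC/C(C)=C/C=C(/C(C)C)C[C@H](O[Si](CC)(CC)CC)/C(=C/CCC1=CC1=O)C(=O)OC
A4 | alternative 2 | C14 triethylsilyl ether of the target | COC(=O)/C1=C\CCC2=C[C@@H](C/C(C)=C/C=C(/C(C)C)C[C@@H]1O[Si](CC)(CC)CC)OC2=O
A5 | alternative 3 | acyclic butenolide with two methyl-capped alkynes, C14 triethylsilyl ether | CC#CCCC1=C[C@@H](C/C(C)=C/C=C(/C(C)C)C[C@H](O[Si](CC)(CC)CC)C#CC)OC1=O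
A6 | alternative 3 | 14-membered cycloalkyne, C14 triethylsilyl ether | C1#CCCC2=C[C@@H](C/C(C)=C/C=C(/C(C)C)C[C@@H]1O[Si](CC)(CC)CC)OC2=O
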